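## The problem

The target **34** is one carbocycle, a cyclohept-2-enone whose seven ring carbons carry every substituent. In the numbering used throughout, C1 is the ring carbonyl, C2 bears the hydroxymethyl carbon C8, C2=C3 is the enone alkene, C5 is quaternary (CH3 and the chain C14–C15–C16(OOH)–C17(CH3)=CH2), C6 bears the enol ester C12H=C13H–O–C(O)CH=C(CH3)2 and C7 bears the acetonyl group C10–C11(=O)–CH3. The three contiguous ring centres (5S,6S,7S) have C12 cis to the C5 methyl and trans to both the C5 chain and the C7 acetonyl, so one centre set absolutely (C6) can steer C5 and C7; C7 is epimerisable and should rest trans to C6. C16 (S) is insulated by two methylenes and needs reagent control. The allylic hydroperoxide does not survive reductants, phosphines, low-valent metals or strong base; the enol ester acylates any oxygen nucleophile; the 2-(hydroxymethyl)enone is open to nucleophilic epoxidation and conjugate addition; the 1,4-diketone cyclises under base. A stereodefined C16–OOH bond is best made by SN2 displacement with a peroxide anion, and that reagent attacks enones and enol esters, so the endgame order is fixed: protected peroxide first, then enol ester and enone by neutral methods. The feature that allows a short ring synthesis is the way the ring divides: C7–C1(O)–C2(C8) is a three-carbon unit with oxygen on the middle carbon and a carboxyl-level carbon on C2 (a 2-oxyvinyl carbenoid), and C3–C4–C5(CH3)–C6(C12) is an isoprenoid 1,3-diene.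

## Retrosynthesis

**34 from 33.** No skeletal bond is cut. The free hydroperoxide, the C11 ketone and the C8 hydroxyl are released together from a perketal, a methyl enol ether and a silyl ether in **33**. This is preferred to any late bond formation because none of the three groups tolerates further chemistry; the forward step only asks that enol ester, enone and allylic OOH survive cold dilute acid.

**33 from 31.** The C2=C3 alkene is traced to an α-phenylthio ketone (C2–S and C3–H removed as a sulfenic acid). Direct dehydrogenation of a silyl enol ether would put the enone in place before the peroxide anion is used; the sulfide keeps C2/C3 saturated through that step and blocks C2 against enolisation. The forward elimination must go toward C3 and not toward the oxygen-bearing C8.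

**31 from 27 and 30.** The C12=C13 bond is cut by a Wittig disconnection to the C12 aldehyde **27** and the acyloxymethyl phosphonium salt **30** (from **28** via **29**). Acylation of an aldehyde enolate would need strong base next to a peroxide and one more carbon on the ring side. **27** comes from perketal **25** by selective desilylation (**26**) and oxidation.

**25 from 22 and 24.** The C16–O bond is cut. SN2 alkylation of the mono-protected hydrogen peroxide **24** (from **23**) by mesylate **22** inverts C16, so the 16R alcohol **21** is needed. A singlet-oxygen ene reaction would give no control at C16 and a regioisomeric tertiary hydroperoxide. The substrate at this stage carries no enone, enol ester or free methyl ketone.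

**21 from 17 and 19.** The C7–C10 bond is cut to the C7 enolate of **17** and 2-methoxyallyl bromide **19** (from **18**), an acetonyl equivalent that stays masked as an enol ether until the last step. C7 is the only enolisable position of **17**; alkylation anti to the C6 substituent gives the trans arrangement.

**17 from 16, 14 and 13.** The C2–S bond comes from sulfenylation of the regiodefined silyl enol ether **16**. The C8 hydroxymethyl comes from hydride reduction of the ester of **13** (diol **14**), followed by differentiated silylation. The ester carbon thus becomes C8 and no separate hydroxymethylation is needed.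

**13 from 12, 10 and 11.** The C16 carbinol is traced to the isopropenyl ketone **12** by Corey–Bakshi–Shibata reduction, and the C16–C17 bond to Weinreb amide **10** and isopropenylmagnesium bromide **11**. Reagent control is used because no ring centre is close enough to direct C16.

**10 from 8 and 9.** The C5–C14 bond is cut to a tertiary C5 radical, generated by hydrogen-atom transfer to the C4=C5 alkene of **8**, and the acrylamide **9**. This makes the quaternary centre and saturates C4 in one step; the forward reaction must add anti to the C6 substituent.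

**8 from 3 and 6 (key).** C2–C3 and C6–C7 are cut. Cycloheptadiene **8** is the Cope product of cis-divinylcyclopropane **7**, which arises from the siloxyvinyl diazoacetate **3** and diene **6**. Both are achiral; the catalyst sets C6.

**3 from 1; 6 from 4.** Diazo transfer and enol silylation convert methyl acetoacetate **1** (via **2**) into **3**. Silylation (**5**) and semihydrogenation convert enynol **4** into **6**.

## Roads not taken

**Alternative 1:** An intramolecular oxidopyrylium (5+2) cycloaddition cuts C4–C5 and C6–C7. Triethylamine would expel acetate from the acetoxypyranone **A1**, and the 3-oxidopyrylium would add across the tethered C5=C6 enoate to give the oxygen-bridged cycloadduct **A2**.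
- Merits: the quaternary centre C5 and the centres C6 and C7 are all formed in one intramolecular step, with their relative configuration fixed by the E alkene and the tether. In this respect it is better than the chosen plan, which sets C5 and C7 in two separate substrate-controlled steps.
- Weak points: the 2π partner is a β,β-disubstituted enoate, a sluggish dipolarophile. The bridge leaves oxygen on C4 and C7 that the target lacks, so a reductive C7–O cleavage and a C4 deoxygenation follow. The lactone carbonyl C12 must be brought to the aldehyde level and C11 oxidised. Facial control rests on a remote carbinol centre in the tether.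
- Comparison: **A1** needs a long linear preparation, whereas the chosen plan builds the ring from two achiral two-step fragments with catalyst control and sets against the alternative's stereochemical economy the absence of any oxygen-excision sequence.

**Alternative 2:** A type-two carbonyl-ene closure cuts C3–C4. Me2AlCl would activate the aldehyde of **A3**, which bonds to the terminal alkene carbon while a methyl hydrogen passes to oxygen, giving the methylenecycloheptanol **A4**.
- Merits: C6 and C7 are fixed in an acyclic precursor by reliable acyclic methods, and the alkyne that becomes the acetonyl group is already in place. This removes the C7 alkylation risk of the chosen plan, a real advantage.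
- Weak points: a seven-membered ene closure is entropically harder than the six-membered cases on which the reaction is dependable. C5 is still not quaternary, and the exocyclic methylene of **A4** would need the same radical addition with the same facial question. C8 is absent and must be added after dehydration of the C3 carbinol toward C2.
- Comparison: the chosen plan delivers C8, the C1 oxygen and the C4=C5 alkene for the quaternary centre in the ring-forming step itself.

**Alternative 3:** A one-carbon ring expansion cuts C1–C2 and C2–C3. Dibromocarbene (bromoform, KOt-Bu) would add to the silyl enol ether **A5** of a six-membered ketone, and opening of the dibromocyclopropane would give the 2-bromocyclohept-2-enone **A6**.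
- Merits: C5 and C6 can be set on a cyclohexanone by well-tried conjugate-addition chemistry. **A6** already has the C2=C3 enone, regiochemically unambiguous, with a bromide as the handle for C8. On this point the alternative is better than the chosen plan, which has to mask the enone as a sulfide and unmask it late.
- Weak points: the carbene is generated with strong base in the presence of the electron-rich isopropenyl alkene. The Δ1,3 enol ether must be formed regioselectively against enolisation toward C7. C8 still needs a one-carbon coupling, C7 still needs alkylation, and the enone of **A6** is present from then on, so the peroxide conflict is sharper.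
- Comparison: the chosen plan sets against this its catalytic, convergent ring synthesis and the fact that C8 comes with the diazo fragment.

Key step: step 5

Assumption: the sense of induction of the dirhodium catalyst is assigned by analogy with the accepted model for this catalyst class (Rh2(R-PTAD)4 giving the (1S,2R)-cyclopropane **7** and hence 6S-**8**); if the opposite sense is found, Rh2(S-PTAD)4 is used with no other change.

Remark: descriptors such as 5R or 16R refer to the skeleton numbering above; the C5 descriptor changes with the substituents while the geometry stays the same.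

## Route

Step 1
Reactants: 1 methyl acetoacetate
Product: 2 methyl 2-diazo-3-oxobutanoate
Conditions: 4-acetamidobenzenesulfonyl azide, Et3N, MeCN, 0 °C → rt
Reagents that add atoms: 4-acetamidobenzenesulfonyl azide, CC(=O)Nc1ccc(cc1)S(=O)(=O)N=[N+]=[N-]
Why: Regitz diazo transfer to the activated methylene of a β-keto ester; the sulfonyl azide delivers N2 and leaves as the sulfonamide.

Step 2
Reactants: 2 methyl 2-diazo-3-oxobutanoate
Product: 3 methyl 3-[(tert-butyldimethylsilyl)oxy]-2-diazobut-3-enoate
Conditions: TBSOTf, Et3N, CH2Cl2, 0 °C
Reagents that add atoms: tert-butyldimethylsilyl trifluoromethanesulfonate, CC(C)(C)[Si](C)(C)OS(=O)(=O)C(F)(F)F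
Why: Silyl triflate/amine enolisation of the acetyl group; the diazo carbon has no hydrogen, so only the methyl ketone can be enolised.

Step 3
Reactants: 4 (E)-3-methylpent-2-en-4-yn-1-ol
Product: 5 tert-butyldiphenylsilyl ether of 4
Conditions: TBDPSCl, imidazole, CH2Cl2, rt
Reagents that add atoms: tert-butyl(chloro)diphenylsilane, CC(C)(C)[Si](Cl)(c1ccccc1)c1ccccc1
Why: Standard silylation of a primary allylic alcohol; the bulky group later shields the neighbouring allylic C–H bonds from the carbenoid and one face of C5.

Step 4
Reactants: 5 enyne silyl ether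
Product: 6 tert-butyl{[(E)-3-methylpenta-2,4-dien-1-yl]oxy}diphenylsilane
Conditions: H2 (1 atm), Pd/CaCO3–Pb(OAc)2 (Lindlar catalyst), quinoline, hexane, rt
Reagents that add atoms: none
Why: Lindlar semihydrogenation of the terminal alkyne of a conjugated enyne to a vinyl group; the trisubstituted E alkene is untouched.

Step 5
Reactants: 3 siloxyvinyl diazoacetate; 6 (E)-diene silyl ether
Product: 8 methyl (4S)-2-[(tert-butyldimethylsilyl)oxy]-4-{[(tert-butyldiphenylsilyl)oxy]methyl}-5-methylcyclohepta-1,5-diene-1-carboxylate, via cis-divinylcyclopropane 7 (not isolated)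
Conditions: Rh2(R-PTAD)4 (dirhodium tetrakis[(R)-(1-adamantyl)(N-phthalimido)acetate], 1 mol %), 6 (1.5 equiv), hexanes, −26 °C, slow addition of 3; then rt
Reagents that add atoms: none
Why: Rh2(R-PTAD)4 extrudes N2 from 3 to give a donor/acceptor 2-siloxyvinyl carbenoid of divalent rhodium, which adds to the monosubstituted C3=C4 alkene of 6 in a concerted, asynchronous [2+1] step to give cis-divinylcyclopropane 7, the ester and not the vinyl donor ending trans to the diene residue. 7 then undergoes a Cope [3,3] shift through the boat transition state at or below room temperature, breaking C2–C4 and forming C6–C7. The closest known reaction type is the dirhodium tetracarboxylate-catalysed tandem cyclopropanation/Cope rearrangement (formal (4+3) cycloaddition) of 2-siloxyvinyldiazoacetates with 1,3-dienes. The three-membered ring is closed by carbenoid [2+1] addition and the seven-membered ring by sigmatropic ring expansion of that cyclopropane, not by an end-to-end cyclisation. The only new stereocentre, C6, is controlled by the chiral carboxylate ligands, which select the alkene face in the cyclopropanation; the boat geometry and the E alkene (H, not CH2OSi, pointing inward) pass this choice stereospecifically to C6. Site selectivity for the vinyl group over the trisubstituted alkene follows from the steric preference of donor/acceptor carbenoids for monosubstituted alkenes. Chemoselectivity over insertion into the allylic C–H bonds next to oxygen is secured by the much faster cyclopropanation of the diene and by the bulk of the TBDPS group.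

Step 6
Reactants: 8 cycloheptadiene ester; 9 N-methoxy-N-methylacrylamide
Product: 10 (5R,6S) Weinreb amide with quaternary C5
Conditions: Fe(acac)3 (0.5 equiv), PhSiH3, 9 (3 equiv), EtOH–(CH2OH)2 5:1, 60 °C
Reagents that add atoms: none
Why: Metal-hydride hydrogen-atom-transfer Giese reaction: H• is delivered to C4 (Markovnikov), the tertiary C5 radical adds to the acrylamide and the adduct radical is reduced and protonated. Bond formation anti to the neighbouring C6 CH2OTBDPS group sets C5 with CH3 cis and the chain trans to it; the tetrasubstituted push–pull enol ether is too hindered for hydrogen-atom transfer.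

Step 7
Reactants: 10 Weinreb amide; 11 isopropenylmagnesium bromide
Product: 12 (5R,6S) isopropenyl ketone
Conditions: 11 (2.5 equiv), THF, −20 → 0 °C; aq. NH4Cl
Reagents that add atoms: none
Why: Weinreb ketone synthesis; the chelated tetrahedral intermediate prevents over-addition, and the conjugated β-siloxy enoate is far less electrophilic than the amide at this temperature.

Step 8
Reactants: 12 isopropenyl ketone
Product: 13 (5R,6S,16R) allylic alcohol
Conditions: (S)-2-methyl-CBS-oxazaborolidine (0.3 equiv), catecholborane, toluene, −78 °C; MeOH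
Reagents that add atoms: none
Why: Corey–Bakshi–Shibata reduction with the isopropenyl group as the large substituent, so the (S)-catalyst gives the 16R carbinol; catecholborane avoids hydroboration of the 1,1-disubstituted alkene.

Step 9
Reactants: 13 allylic alcohol ester
Product: 14 (5R,6S,16R) diol with C8 hydroxymethyl
Conditions: i-Bu2AlH (4 equiv), CH2Cl2, −78 °C; Rochelle salt
Reagents that add atoms: none
Why: Hydride reduction of the vinylogous carbonate ester to the primary allylic alcohol without touching the silyl enol ether; the acid-sensitive product is used without chromatography.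

Step 10
Reactants: 14 diol
Product: 16 (5R,6S,16R) tris-silyl ether with C8 OTBS and C16 OTMS, via C8 mono-TBS ether 15 (not isolated)
Conditions: TBSCl (1.1 equiv), imidazole, CH2Cl2, −20 → 0 °C; then TMSCl, 0 °C
Reagents that add atoms: tert-butyl(chloro)dimethylsilane, CC(C)(C)[Si](C)(C)Cl; chlorotrimethylsilane, C[Si](C)(C)Cl
Why: Primary-selective silylation followed in the same flask by trimethylsilylation of the secondary carbinol; the TMS ether is chosen because it can later be removed by methanolysis without acid or fluoride.

Step 11
Reactants: 16 tris-silyl ether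
Product: 17 (5S,6S,16R) 2-(phenylthio) ketone, C2 epimers
Conditions: PhSCl (1.05 equiv, from PhSSPh and SO2Cl2), CH2Cl2, −78 °C
Reagents that add atoms: benzenesulfenyl chloride, ClSc1ccccc1
Why: Sulfenylation of a silyl enol ether at the enol carbon C2, which is far more nucleophilic than the isopropenyl alkene at −78 °C. The sulfide masks the later C2=C3 enone and leaves C7 as the only enolisable position; the C2 centre is destroyed in step 22.

Step 12
Reactants: 18 1-bromo-2,2-dimethoxypropane
Product: 19 3-bromo-2-methoxyprop-1-ene (2-methoxyallyl bromide)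
Conditions: i-Pr2NEt·TsOH (cat.), neat, 150 °C, distil
Reagents that add atoms: none
Why: Acid-catalysed loss of methanol from the bromoketone dimethyl ketal gives the acetonyl-cation equivalent, used as the distillate.

Step 13
Reactants: 17 2-(phenylthio) ketone; 19 2-methoxyallyl bromide
Product: 21 (5S,6S,7S,16R) C7-alkylated ketone with free C16 hydroxyl, via C7-alkylated TMS ether 20 (not isolated)
Conditions: LiN(i-Pr)2 (1.1 equiv), THF, −78 °C; 19, −78 → −20 °C; then MeOH, K2CO3, 0 °C
Reagents that add atoms: none
Why: The lithium enolate (only C7 carries α-hydrogens) is C-alkylated by the allylic bromide on the face anti to the C6 substituent, setting C7 trans to C6, which is also the arrangement reached by base equilibration. K2CO3/MeOH then cleaves only the TMS ether.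

Step 14
Reactants: 21 C16 alcohol
Product: 22 (5S,6S,7S,16R) C16 mesylate
Conditions: MsCl, Et3N, CH2Cl2, −20 °C
Reagents that add atoms: methanesulfonyl chloride, CS(=O)(=O)Cl
Why: Standard mesylation of a secondary alcohol with retention; the allylic mesylate is used at once without chromatography.

Step 15
Reactants: 23 2,3-dimethylbut-2-ene
Product: 24 2-methoxyprop-2-yl hydroperoxide
Conditions: O3, MeOH–CH2Cl2, −78 °C
Reagents that add atoms: ozone, [O-][O+]=O; methanol, CO
Why: Ozonolysis in methanol; the carbonyl oxide is trapped by the solvent as the α-methoxy hydroperoxide, a mono-protected hydrogen peroxide.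

Step 16
Reactants: 22 C16 mesylate; 24 2-methoxyprop-2-yl hydroperoxide
Product: 25 (5S,6S,7S,16S) 2-methoxyprop-2-yl peroxide (perketal)
Conditions: 24 (2 equiv), CsOH·H2O (2 equiv), DMF, 0 °C
Reagents that add atoms: none
Why: SN2 alkylation of a hydroperoxide anion by a secondary sulfonate with inversion gives the 16S peroxide. At this stage the substrate has no enone, enol ester or free methyl ketone, and the ketone has no β-leaving group, so the peroxide anion and the base find no other target.

Step 17
Reactants: 25 perketal
Product: 26 (5S,6S,7S,16S) C12 primary alcohol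
Conditions: Bu4NF, AcOH (1:1), DMF–H2O, rt
Reagents that add atoms: none
Why: Acetic acid-buffered fluoride cleaves the TBDPS ether in preference to the neopentyl-type TBS ether on C8; buffering also guards the secondary peroxide against base-induced Kornblum–DeLaMare fragmentation.

Step 18
Reactants: 26 primary alcohol
Product: 27 (5S,6S,7S,16S) C12 aldehyde
Conditions: Dess–Martin periodinane, NaHCO3, CH2Cl2, 0 °C → rt
Reagents that add atoms: none
Why: Dess–Martin oxidation under buffered conditions tolerated by the perketal, the enol ether and the sulfide; any hemiketal with the C1 ketone is in equilibrium with the open alcohol.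

Step 19
Reactants: 28 3-methylbut-2-enoyl chloride
Product: 29 chloromethyl 3-methylbut-2-enoate
Conditions: (CH2O)n, ZnCl2 (cat.), neat, 60 °C
Reagents that add atoms: paraformaldehyde (as formaldehyde), C=O
Why: ZnCl2-catalysed insertion of formaldehyde into the acyl chloride, the standard preparation of chloromethyl esters.

Step 20
Reactants: 29 chloromethyl 3-methylbut-2-enoate
Product: 30 {[(3-methylbut-2-enoyl)oxy]methyl}triphenylphosphonium chloride
Conditions: PPh3, MeCN, 80 °C
Reagents that add atoms: triphenylphosphine, c1ccc(cc1)P(c1ccccc1)c1ccccc1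
Why: SN2 quaternisation of the phosphine by the activated α-acyloxy chloride.

Step 21
Reactants: 27 aldehyde; 30 acyloxymethyl phosphonium chloride
Product: 31 (5S,6S,7S,16S) (E)-enol ester
Conditions: 30 (2 equiv), NaN(SiMe3)2, THF, −78 °C; then 27, −78 → 0 °C; separation from the Z isomer
Reagents that add atoms: none
Why: Wittig olefination with an (acyloxymethylene)phosphorane forms the C12=C13 enol ester directly under aprotic conditions that a dialkyl peroxide tolerates. The aldehyde reacts in preference to the hindered α-quaternary ketone, and the E isomer is taken on.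

Step 22
Reactants: 31 enol ester sulfide
Product: 33 (5S,6S,7S,16S) cyclohept-2-enone, via sulfoxide 32 (not isolated)
Conditions: mCPBA (1.0 equiv), NaHCO3, CH2Cl2, −78 °C; then CaCO3, toluene, 50 °C
Reagents that add atoms: none
Why: The sulfide is oxidised at −78 °C faster than any alkene present, and the tertiary α-keto sulfoxide undergoes thermal syn-elimination. Elimination toward a carbon bearing oxygen is disfavoured, so the hydrogen is taken from C3 and the endocyclic enone results.

Step 23
Reactants: 33 protected enone
Product: 34 target hydroperoxide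
Conditions: aq. HF (48%), MeCN, 0 °C
Reagents that add atoms: water, O
Why: Dilute aqueous acid with fluoride cleaves the primary allylic TBS ether and hydrolyses both the 2-methoxyallyl enol ether (to the C11 ketone) and the perketal (to the hydroperoxide); enol ester, enone and allylic hydroperoxide tolerate these conditions, and no stereocentre is touched.

## Compound list

1 | methyl acetoacetate | COC(=O)CC(C)=O | starting material
2 | methyl 2-diazo-3-oxobutanoate | COC(=O)C(=[N+]=[N-])C(C)=O | intermediate
3 | methyl 3-[(tert-butyldimethylsilyl)oxy]-2-diazobut-3-enoate | COC(=O)C(=[N+]=[N-])C(=C)O[Si](C)(C)C(C)(C)C | intermediate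
4 | (E)-3-methylpent-2-en-4-yn-1-ol | C#C/C(C)=C/CO | starting material
5 | tert-butyl{[(E)-3-methylpent-2-en-4-yn-1-yl]oxy}diphenylsilane | C#C/C(C)=C/CO[Si](c1ccccc1)(c1ccccc1)C(C)(C)C | intermediate
6 | tert-butyl{[(E)-3-methylpenta-2,4-dien-1-yl]oxy}diphenylsilane | C=C/C(C)=C/CO[Si](c1ccccc1)(c1ccccc1)C(C)(C)C | intermediate
7 | methyl (1S,2R)-1-{1-[(tert-butyldimethylsilyl)oxy]vinyl}-2-{(E)-4-[(tert-butyldiphenylsilyl)oxy]but-2-en-2-yl}cyclopropane-1-carboxylate (vinyl and alkenyl groups cis) | COC(=O)[C@@]1(C(=C)O[Si](C)(C)C(C)(C)C)C[C@@H]1/C(C)=C/CO[Si](c1ccccc1)(c1ccccc1)C(C)(C)C | intermediate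
8 | methyl (4S)-2-[(tert-butyldimethylsilyl)oxy]-4-{[(tert-butyldiphenylsilyl)oxy]methyl}-5-methylcyclohepta-1,5-diene-1-carboxylate (skeleton: C1 OTBS enol ether, C2 CO2Me, C4=C5, 6S) | CC1=CCC(C(=O)OC)=C(O[Si](C)(C)C(C)(C)C)C[C@@H]1CO[Si](c2ccccc2)(c2ccccc2)C(C)(C)C | intermediate
9 | N-methoxy-N-methylacrylamide | C=CC(=O)N(C)OC | starting material
10 | (5R,6S) Weinreb amide: cyclohept-1-ene with 1-OTBS, 2-CO2Me, 5-CH3, 5-CH2CH2C(O)N(OMe)Me (trans to the C6 group) and 6-CH2OTBDPS | CON(C)C(=O)CC[C@@]1(C)CCC(C(=O)OC)=C(O[Si](C)(C)C(C)(C)C)C[C@@H]1CO[Si](c1ccccc1)(c1ccccc1)C(C)(C)C | intermediate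
11 | isopropenylmagnesium bromide | C=C(C)[Mg]Br | starting material
12 | (5R,6S) isopropenyl ketone: as 10 with 5-(4-methyl-3-oxopent-4-enyl) | C=C(C)C(=O)CC[C@@]1(C)CCC(C(=O)OC)=C(O[Si](C)(C)C(C)(C)C)C[C@@H]1CO[Si](c1ccccc1)(c1ccccc1)C(C)(C)C | intermediate
13 | (5R,6S,16R) allylic alcohol: as 12 with 5-[(3R)-3-hydroxy-4-methylpent-4-enyl] | C=C(C)[C@@H](CC[C@@]1(C)CCC(C(=O)OC)=C(O[Si](C)(C)C(C)(C)C)C[C@@H]1CO[Si](c1ccccc1)(c1ccccc1)C(C)(C)C)O | intermediate
14 | (5R,6S,16R) diol: as 13 with 2-CH2OH in place of the ester | C=C(C)[C@@H](CC[C@@]1(C)CCC(CO)=C(O[Si](C)(C)C(C)(C)C)C[C@@H]1CO[Si](c1ccccc1)(c1ccccc1)C(C)(C)C)O | intermediate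
15 | (5R,6S,16R) C8 mono-TBS ether of 14 (C16 hydroxyl free) | C=C(C)[C@@H](CC[C@@]1(C)CCC(CO[Si](C)(C)C(C)(C)C)=C(O[Si](C)(C)C(C)(C)C)C[C@@H]1CO[Si](c1ccccc1)(c1ccccc1)C(C)(C)C)O | intermediate
16 | (5R,6S,16R) tris-silyl ether: 1-OTBS enol ether, 2-CH2OTBS, 16-OTMS, 6-CH2OTBDPS | C=C(C)[C@@H](CC[C@@]1(C)CCC(CO[Si](C)(C)C(C)(C)C)=C(O[Si](C)(C)C(C)(C)C)C[C@@H]1CO[Si](c1ccccc1)(c1ccccc1)C(C)(C)C)O[Si](C)(C)C | intermediate
17 | (5S,6S,16R) 2-(phenylthio)-2-(TBSOCH2)cycloheptanone with 5-CH3, 5-[(3R)-4-methyl-3-(TMSO)pent-4-enyl], 6-CH2OTBDPS (C2 epimers) | C=C(C)[C@@H](CC[C@@]1(C)CCC(CO[Si](C)(C)C(C)(C)C)(Sc2ccccc2)C(=O)C[C@@H]1CO[Si](c1ccccc1)(c1ccccc1)C(C)(C)C)O[Si](C)(C)C | intermediate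
18 | 1-bromo-2,2-dimethoxypropane | CC(OC)(OC)CBr | starting material
19 | 3-bromo-2-methoxyprop-1-ene | C=C(OC)CBr | intermediate
20 | (5S,6S,7S,16R) C7-alkylated TMS ether: as 17 with 7-(2-methoxyprop-2-enyl) trans to the C6 group | C=C(C)[C@@H](CC[C@@]1(C)CCC(CO[Si](C)(C)C(C)(C)C)(Sc2ccccc2)C(=O)[C@@H](CC(=C)OC)[C@@H]1CO[Si](c1ccccc1)(c1ccccc1)C(C)(C)C)O[Si](C)(C)C | intermediate
21 | (5S,6S,7S,16R) alcohol: as 20 with free C16 hydroxyl | C=C(C)[C@@H](CC[C@@]1(C)CCC(CO[Si](C)(C)C(C)(C)C)(Sc2ccccc2)C(=O)[C@@H](CC(=C)OC)[C@@H]1CO[Si](c1ccccc1)(c1ccccc1)C(C)(C)C)O | intermediate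
22 | (5S,6S,7S,16R) C16 methanesulfonate of 21 | C=C(C)[C@@H](CC[C@@]1(C)CCC(CO[Si](C)(C)C(C)(C)C)(Sc2ccccc2)C(=O)[C@@H](CC(=C)OC)[C@@H]1CO[Si](c1ccccc1)(c1ccccc1)C(C)(C)C)OS(C)(=O)=O | intermediate
23 | 2,3-dimethylbut-2-ene | CC(C)=C(C)C | starting material
24 | 2-methoxyprop-2-yl hydroperoxide | COC(C)(C)OO | intermediate
25 | (5S,6S,7S,16S) perketal: as 22 with 16-OO–C(CH3)2OCH3 (inverted) | C=C(C)[C@H](CC[C@@]1(C)CCC(CO[Si](C)(C)C(C)(C)C)(Sc2ccccc2)C(=O)[C@@H](CC(=C)OC)[C@@H]1CO[Si](c1ccccc1)(c1ccccc1)C(C)(C)C)OOC(C)(C)OC | intermediate
26 | (5S,6S,7S,16S) C12 alcohol: as 25 with 6-CH2OH | C=C(C)[C@H](CC[C@@]1(C)CCC(CO[Si](C)(C)C(C)(C)C)(Sc2ccccc2)C(=O)[C@@H](CC(=C)OC)[C@@H]1CO)OOC(C)(C)OC | intermediate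
27 | (5S,6S,7S,16S) C12 aldehyde: as 25 with 6-CHO | C=C(C)[C@H](CC[C@@]1(C)CCC(CO[Si](C)(C)C(C)(C)C)(Sc2ccccc2)C(=O)[C@@H](CC(=C)OC)[C@@H]1C=O)OOC(C)(C)OC | intermediate
28 | 3-methylbut-2-enoyl chloride | CC(C)=CC(=O)Cl | starting material
29 | chloromethyl 3-methylbut-2-enoate | CC(C)=CC(=O)OCCl | intermediate
30 | {[(3-methylbut-2-enoyl)oxy]methyl}triphenylphosphonium chloride | CC(C)=CC(=O)OC[P+](c1ccccc1)(c1ccccc1)c1ccccc1.[Cl-] | intermediate
31 | (5S,6S,7S,16S) enol ester: as 27 with 6-[(E)-2-(3-methylbut-2-enoyloxy)ethenyl] | C=C(C)[C@H](CC[C@@]1(C)CCC(CO[Si](C)(C)C(C)(C)C)(Sc2ccccc2)C(=O)[C@@H](CC(=C)OC)[C@@H]1/C=C/OC(=O)C=C(C)C)OOC(C)(C)OC | intermediate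
32 | (5S,6S,7S,16S) 2-(phenylsulfinyl) ketone from 31 | C=C(C)[C@H](CC[C@@]1(C)CCC(CO[Si](C)(C)C(C)(C)C)(S(=O)c2ccccc2)C(=O)[C@@H](CC(=C)OC)[C@@H]1/C=C/OC(=O)C=C(C)C)OOC(C)(C)OC | intermediate
33 | (5S,6S,7S,16S) cyclohept-2-enone with 2-CH2OTBS, 7-(2-methoxyprop-2-enyl), 6-(E)-enol ester and 16-perketal | C=C(C)[C@H](CC[C@@]1(C)CC=C(CO[Si](C)(C)C(C)(C)C)C(=O)[C@@H](CC(=C)OC)[C@@H]1/C=C/OC(=O)C=C(C)C)OOC(C)(C)OC | intermediate
34 | CNP0216745.1, (5S,6S,7S,16S): 2-(hydroxymethyl)cyclohept-2-enone with 5-CH3, 5-[(3S)-3-hydroperoxy-4-methylpent-4-enyl], 6-[(E)-2-(3-methylbut-2-enoyloxy)ethenyl], 7-(2-oxopropyl) | C=C(C)[C@H](CC[C@@]1(C)CC=C(CO)C(=O)[C@@H](CC(C)=O)[C@@H]1/C=C/OC(=O)C=C(C)C)OO | target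

## Step count and least certain steps

Total: 23 steps. Longest linear sequence: 17 steps (1, 2, 5–11, 13, 14, 16–18, 21–23 from methyl acetoacetate; the same length from 4 through steps 3 and 4).

**Step 5 (key).** The most likely failure is incomplete facial discrimination in the cyclopropanation, because the 2-siloxy group makes the carbenoid less selective with some ligand sets. Carbenoid insertion into the allylic C–H bonds next to the silyl ether oxygen and carbenoid dimerisation are the competing processes. Fallback: catalyst control is replaced by resolution. The route sets out from 3 and 6, which are joined with achiral dirhodium tetrapivalate, Rh2(OPiv)4, in hexanes at room temperature. The racemate is resolved by preparative chromatography on a chiral stationary phase; the enantiomer of the cycloheptadiene ester F1 is set aside, and the route is rejoined at 8.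

**Step 16.** The secondary allylic mesylate can suffer SN2′ attack at the terminal methylene, E2 elimination to a 1,3-diene, or partial ionisation with erosion of configuration; the bulk of the protected peroxide nucleophile favours these side processes. Fallback: setting out from 22, direct perhydrolysis with the smaller hydroperoxide anion (50% H2O2, KOH, MeOH–THF, 0 °C) gives the free 16S hydroperoxide F9. This is then ketalised (2-methoxypropene, cat. PPTS, CH2Cl2, 0 °C), returning to the route at 25.

**Step 21.** The olefination is expected to give a mixture of alkene isomers, and slow addition to the hindered, α-branched aldehyde leaves time for enolisation and epimerisation at C6. Fallback: setting out from 27, kinetic control is replaced by equilibration. The co-formed Z enol ester F10 is separated and isomerised by reversible thiyl-radical addition (PhSSPh cat., visible light, benzene, rt) to the E isomer, in which the bulky ring carbon and the acyloxy group are trans; the route is rejoined at 31.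

**Step 6.** The planar C5 radical is biased only by the adjacent CH2OTBDPS group, so poor facial selectivity at 60 °C is the main risk; ethanolysis of the silyl enol ether in the hot protic medium is the second. Fallback: the radical is generated at room temperature in an aprotic medium. Setting out from 8, Mukaiyama hydration (Co(acac)2, PhSiH3, O2, i-PrOH, 0 °C) gives the C5 tertiary alcohol F2 (either epimer serves). Oxalyl chloride followed by N-hydroxyphthalimide and Et3N gives the tert-alkyl N-phthalimidoyl oxalate F3. Visible-light photoredox fragmentation (Ru(bpy)3(PF6)2, Hantzsch ester, i-Pr2NEt·HBF4, CH2Cl2, blue light, rt) in the presence of 9 returns to the route at 10.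

**Step 13.** The enolate next to the substituted C6 is hindered, so slow alkylation, proton transfer and incomplete facial selectivity at C7 are possible. Fallback: C7 is alkylated earlier, through a β-keto ester polyanion. Setting out from 13, the enol silyl ether is cleaved (K2CO3, MeOH) to the β-keto ester alcohol F4. Its trianion (LiN(i-Pr)2, 3.3 equiv, THF, −78 → 0 °C) is alkylated with 19 at the γ-carbon C7 to give the alkylated β-keto ester F5. O-Silylation of its sodium enolate (NaH, 1 equiv; TBSCl) gives the silyl enol ether ester F6, and i-Bu2AlH reduction gives the diol F7. The two-stage silylation of step 10 gives the tris-silyl ether F8. Sulfenylation as in step 11 then gives 20, which is isolated and methanolysed (K2CO3, MeOH) to rejoin the route at 21.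

## Further compounds

F1 | step 5 | methyl (4R)-2-[(tert-butyldimethylsilyl)oxy]-4-{[(tert-butyldiphenylsilyl)oxy]methyl}-5-methylcyclohepta-1,5-diene-1-carboxylate (enantiomer of 8) | CC1=CCC(C(=O)OC)=C(O[Si](C)(C)C(C)(C)C)C[C@H]1CO[Si](c2ccccc2)(c2ccccc2)C(C)(C)C
F2 | step 6 | (6R) C5 tertiary alcohol from hydration of the C4=C5 alkene of 8 (C5 epimers) | CC1(O)CCC(C(=O)OC)=C(O[Si](C)(C)C(C)(C)C)C[C@@H]1CO[Si](c2ccccc2)(c2ccccc2)C(C)(C)C
F3 | step 6 | (6R) tert-alkyl N-phthalimidoyl oxalate of F2 | CC1(OC(=O)C(=O)ON2C(=O)c3ccccc3C2=O)CCC(C(=O)OC)=C(O[Si](C)(C)C(C)(C)C)C[C@@H]1CO[Si](c2ccccc2)(c2ccccc2)C(C)(C)C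
F4 | step 13 | (5R,6S,16R) β-keto ester alcohol from desilylation of 13 | C=C(C)[C@@H](CC[C@@]1(C)CCC(C(=O)OC)C(=O)C[C@@H]1CO[Si](c1ccccc1)(c1ccccc1)C(C)(C)C)O
F5 | step 13 | (5R,6S,7S,16R) C7-(2-methoxyprop-2-enyl) β-keto ester alcohol | C=C(C)[C@@H](CC[C@@]1(C)CCC(C(=O)OC)C(=O)[C@@H](CC(=C)OC)[C@@H]1CO[Si](c1ccccc1)(c1ccccc1)C(C)(C)C)O
F6 | step 13 | (5R,6S,7S,16R) C1 TBS enol ether ester of F5 | C=C(C)[C@@H](CC[C@@]1(C)CCC(C(=O)OC)=C(O[Si](C)(C)C(C)(C)C)[C@@H](CC(=C)OC)[C@@H]1CO[Si](c1ccccc1)(c1ccccc1)C(C)(C)C)O
F7 | step 13 | (5R,6S,7S,16R) diol with C8 hydroxymethyl from F6 | C=C(C)[C@@H](CC[C@@]1(C)CCC(CO)=C(O[Si](C)(C)C(C)(C)C)[C@@H](CC(=C)OC)[C@@H]1CO[Si](c1ccccc1)(c1ccccc1)C(C)(C)C)O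
F8 | step 13 | (5R,6S,7S,16R) tris-silyl ether of F7 (C8 OTBS, C16 OTMS) | C=C(C)[C@@H](CC[C@@]1(C)CCC(CO[Si](C)(C)C(C)(C)C)=C(O[Si](C)(C)C(C)(C)C)[C@@H](CC(=C)OC)[C@@H]1CO[Si](c1ccccc1)(c1ccccc1)C(C)(C)C)O[Si](C)(C)C
F9 | step 16 | (5S,6S,7S,16S) free hydroperoxide corresponding to 25 | C=C(C)[C@H](CC[C@@]1(C)CCC(CO[Si](C)(C)C(C)(C)C)(Sc2ccccc2)C(=O)[C@@H](CC(=C)OC)[C@@H]1CO[Si](c1ccccc1)(c1ccccc1)C(C)(C)C)OO
F10 | step 21 | (5S,6S,7S,16S) Z isomer of enol ester 31 | C=C(C)[C@H](CC[C@@]1(C)CCC(CO[Si](C)(C)C(C)(C)C)(Sc2ccccc2)C(=O)[C@@H](CC(=C)OC)[C@@H]1/C=C\OC(=O)C=C(C)C)OOC(C)(C)OC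
A1 | alternative 1 | 6-acetoxypyranone carrying the (E)-enoate on an ester tether (acetal and C7 epimers) | C=C(C)[C@@H](CC/C(C)=C/C(=O)O[C@H](C)CC1OC(OC(C)=O)C=C(CO[Si](c2ccccc2)(c2ccccc2)C(C)(C)C)C1=O)O[Si](C)(C)C(C)(C)C
A2 | alternative 1 | 8-oxabicyclo[3.2.1]octenone fused to a δ-lactone | C=C(C)[C@@H](CC[C@@]1(C)[C@@H]2O[C@]3(C(=O)C(CO[Si](c4ccccc4)(c4ccccc4)C(C)(C)C)=C2)C[C@@H](C)OC(=O)[C@H]13)O[Si](C)(C)C(C)(C)C
A3 | alternative 2 | acyclic ketal aldehyde with the isopropenyl ene donor | C=C(C)[C@@H](CO[Si](C)(C)C(C)(C)C)[C@H](CC#C[Si](C)(C)C)C1(CC=O)OCCO1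
A4 | alternative 2 | 5-methylenecycloheptanol ketal | C=C1C[C@@H](O)CC2(OCCO2)[C@@H](CC#C[Si](C)(C)C)[C@@H]1CO[Si](C)(C)C(C)(C)C
A5 | alternative 3 | cyclohexenyl trimethylsilyl enol ether | C=C(C)[C@@H](CC[C@@]1(C)CC=C(O[Si](C)(C)C)C[C@@H]1CO[Si](C)(C)C(C)(C)C)O[Si](C)(C)C(C)(C)C
A6 | alternative 3 | 2-bromocyclohept-2-enone | C=C(C)[C@@H](CC[C@@]1(C)CC=C(Br)C(=O)C[C@@H]1CO[Si](C)(C)C(C)(C)C)O[Si](C)(C)C(C)(C)C
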